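(The readings are calculated for substances that don't exist; noise was put on by code.)

the same everywhere: free catalyst 5 mol%
- blue: substrate 0.075 M; reagent 4 equiv; run made earlier
- red: substrate 0.30 M; reagent 4 equiv; run made earlier
- flask: substrate 0.15 M; reagent 4.00 equiv

- blue (time / h: product / %): 1.33: 13.9; 3.00: 22.9; 4.00: 25.6; 6.00: 31.1; 8.00: 33.0; 10.0: 35.3
- red (time / h: product / %): 0.833: 13.4; 1.33: 17.8; 2.00: 22.1; 2.50: 25.7; 4.00: 29.6; 6.00: 34.0; 10.0: 35.4

(each reading ± 0.5 percentage points)

- the numbers in the tables scatter by 0.5 percentage points (one standard deviation)
- what may be going on: 2 reagent -> homo dimer; catalyst intermediate C -> free catalyst + product; catalyst intermediate A -> by-product + catalyst intermediate B; substrate + catalyst intermediate B -> catalyst intermediate C; catalyst intermediate A -> spent catalyst; reagent + free catalyst -> catalyst intermediate A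

1. apparent order in reagent when 20% of the substrate are converted (percent change of the rate of making product for one percent more reagent charged)

- Start from the leftover: after 10.0 h the blue run has 64.7% of its substrate charge not found as product, and the red run, charged 4.00 times as strongly, has 64.6% not found as product after 10.0 h. The end of the run therefore tells little about the charge, so look at the way there.
- Take two times at equal yield: the blue run read 25.6% at 4.00 h, and the red run read 25.7% at 2.50 h. As a reading, the blue run took 1.60 times as long.
- Go to logarithms: divide the logarithm of that time ratio by the logarithm of the charge ratio. This gives 0.339, the stretch exponent, which is the apparent order of the whole charge scaled together.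
- Treat it as my upper figure for the reagent, since reagent, substrate and catalyst rose together in these runs.
- Use it on the flask, charged twice as strongly as the blue run: expect the blue run's 35.3% after 7.91 h.
- Set beside this the forecast of 0.13, below my upper figure, on the grounds that “Reagent and substrate were always scaled together, so the two are confounded.”
- Read the flask's result: its apparent order in reagent is 0.20, above the forecast and below the stretch exponent.

    2 reagent → homo dimer (k = 2.32 /M/h)
    catalyst intermediate C → free catalyst + product (k = 7.46 /h)
    catalyst intermediate A → by-product + catalyst intermediate B (k = 21.8 /h)
    substrate + catalyst intermediate B → catalyst intermediate C (k = 239 /M/h)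
    catalyst intermediate A → spent catalyst (k = 2.31 /h)
    reagent + free catalyst → catalyst intermediate A (k = 49.5 /M/h)

- Set the stretch exponent's time beside the flask: it gave 7.91 h for 35.3%, and the flask holds 34.7% product at 8.00 h. At 0.291 h in the flask, catalyst intermediate A goes on to catalyst intermediate B 9.4 times as fast as it goes to spent catalyst, and at 8.00 h spent catalyst holds 73.9% of the catalyst charged.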